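**Retrosynthetic overview**

- The last disconnection is the acid hydrolysis of one dioxolane (masking the C5' pentanoyl group) and two methoxymethyl ethers (on the C3 and C5 oxygens of ring A).
- The strategy rests on ring B: the ether oxygen on C1' and the carboxyl carbon on C6' sit on neighbouring ring carbons, C6' is flanked by the bulky acyl-bearing C5', and the C3' methoxy group is remote. The O–C1' and C6'–CO2H bonds are therefore cut together, leaving a C1'–C6' aryne, the ring A aryloxide (oxygen on C6, between the pentyl-bearing C1 and the oxygenated C5) and CO2.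
- The aryne comes from an ortho-silylaryl triflate (triflate on C6', SiMe3 on C1'), made from 1,4-dimethoxybenzene by acylation with ortho-demethylation, bromination, ketalization, and bromine–lithium exchange with retro-Brook shift and triflation.
- The ring A phenol comes from olivetol by formylation, bis-methoxymethylation and Dakin-type oxidation.
- No ring is formed at any stage: both benzene rings are bought and the two branches meet in the key step.

Key step: step 8

Remark: either ortho-silylaryl triflate regioisomer would release the same C1'–C6' aryne. The isomer with the triflate on C6' and SiMe3 on C1' is used because its phenol precursor has the para position blocked by the methoxy group, so the bromine that becomes silicon can only enter ortho to the hydroxyl; the isomer with the triflate on C1' would need a bromination of a 3,5-disubstituted phenol with three open activated positions.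

Remark: the target is taken as the open keto acid drawn; a 2-acylbenzoic acid can equilibrate with its cyclic 3-hydroxyphthalide form, which is regarded as the same compound.

**Route**

Step 1
Reactants: 1 olivetol (5-pentylbenzene-1,3-diol)
Product: 2 2,4-dihydroxy-6-pentylbenzaldehyde
Conditions: POCl3, DMF, 0 °C → rt; then H2O, 50 °C
Reagents that add atoms: N,N-dimethylformamide CN(C)C=O; water O
Why: Vilsmeier–Haack formylation of the resorcinol should go to the ring carbon next to the pentyl group, ortho to one hydroxyl and para to the other, as it does with orcinol.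

Step 2
Reactants: 2 2,4-dihydroxy-6-pentylbenzaldehyde
Product: 3 2,4-bis(methoxymethoxy)-6-pentylbenzaldehyde
Conditions: NaH, MOMCl, THF–DMF, 0 °C → rt
Reagents that add atoms: chloromethyl methyl ether COCCl
Why: Williamson-type O-alkylation of the bis-phenoxide should protect both hydroxyls, the sodium salt overcoming the hydrogen bond of the ortho hydroxyl to the aldehyde.

Step 3
Reactants: 3 2,4-bis(methoxymethoxy)-6-pentylbenzaldehyde
Product: 5 2,4-bis(methoxymethoxy)-6-pentylphenol, via 2,4-bis(methoxymethoxy)-6-pentylphenyl formate 4 (not isolated)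
Conditions: mCPBA, CH2Cl2, 0 °C → rt; then K2CO3 (cat.), MeOH, rt, under argon
Reagents that add atoms: 3-chloroperoxybenzoic acid O=C(OO)c1cccc(Cl)c1
Why: Dakin-type Baeyer–Villiger oxidation should proceed by migration of the electron-rich aryl group to give the aryl formate, which mild methanolysis should cleave to the phenol without touching the methoxymethyl ethers.

Step 4
Reactants: 6 1,4-dimethoxybenzene; 7 pentanoyl chloride
Product: 9 1-(2-hydroxy-5-methoxyphenyl)pentan-1-one, via 1-(2,5-dimethoxyphenyl)pentan-1-one 8 (not isolated)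
Conditions: AlCl3 (2.5 equiv), 1,2-dichloroethane, 0 °C then 60 °C; aq HCl work-up
Reagents that add atoms: none
Why: Friedel–Crafts acylation should be followed in the same flask by chelation-directed AlCl3 cleavage of only the methoxy group ortho to the new carbonyl.

Step 5
Reactants: 9 1-(2-hydroxy-5-methoxyphenyl)pentan-1-one
Product: 10 1-(3-bromo-2-hydroxy-5-methoxyphenyl)pentan-1-one
Conditions: NBS (1.0 equiv), MeCN, 0 °C → rt
Reagents that add atoms: N-bromosuccinimide O=C1CCC(=O)N1Br
Why: Electrophilic aromatic bromination should take the only free position ortho to the hydroxyl (para is blocked by the methoxy group, and the site is meta to the acyl group), and ionic ring bromination of the phenol should outrun alpha-bromination of the ketone.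

Step 6
Reactants: 10 1-(3-bromo-2-hydroxy-5-methoxyphenyl)pentan-1-one
Product: 11 2-bromo-6-(2-butyl-1,3-dioxolan-2-yl)-4-methoxyphenol
Conditions: HOCH2CH2OH (excess), p-TsOH·H2O (cat.), toluene, reflux, Dean–Stark; Et3N quench
Reagents that add atoms: ethylene glycol OCCO
Why: Acid-catalysed ketalization with azeotropic removal of water should convert the aryl ketone into its dioxolane, the aryl bromide and methyl ether being inert.

Step 7
Reactants: 11 2-bromo-6-(2-butyl-1,3-dioxolan-2-yl)-4-methoxyphenol
Product: 14 2-(2-butyl-1,3-dioxolan-2-yl)-4-methoxy-6-(trimethylsilyl)phenyl trifluoromethanesulfonate, via aryl trimethylsilyl ether 12 (not isolated), via lithium 2-silylphenoxide 13 (not isolated)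
Conditions: HMDS, THF, 65 °C, then evaporation; n-BuLi, THF, −78 °C; Tf2O, −78 °C → 0 °C
Reagents that add atoms: hexamethyldisilazane C[Si](C)(C)N[Si](C)(C)C; trifluoromethanesulfonic anhydride O=S(=O)(OS(=O)(=O)C(F)(F)F)C(F)(F)F
Why: O-silylation, bromine–lithium exchange, retro-Brook 1,3-shift of silicon from oxygen to carbon and O-triflation of the lithium phenoxide are the standard sequence to ortho-silylaryl triflates, and the dioxolane is inert to n-BuLi at −78 °C.

Step 8
Reactants: 5 2,4-bis(methoxymethoxy)-6-pentylphenol (1.5 equiv); 14 2-(2-butyl-1,3-dioxolan-2-yl)-4-methoxy-6-(trimethylsilyl)phenyl trifluoromethanesulfonate; 15 carbon dioxide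
Product: 20 2-[2,4-bis(methoxymethoxy)-6-pentylphenoxy]-6-(2-butyl-1,3-dioxolan-2-yl)-4-methoxybenzoic acid, via potassium 2,4-bis(methoxymethoxy)-6-pentylphenoxide 16 (not isolated), via 3-(2-butyl-1,3-dioxolan-2-yl)-5-methoxybenzyne 17 (not isolated), via C6' arylpotassium adduct 18 (not isolated), via potassium benzoate salt 19 (not isolated)
Conditions: KH, THF, 0 °C; then KF, 18-crown-6, CO2 (1 atm), slow addition of 14, THF, 0 °C → rt; cold dilute HCl to pH 3
Reagents that add atoms: none
Why: Proposed new method: fluoride attack on silicon with loss of triflate should give aryne 17, the proton-free aryloxide 16 (preformed with KH) should add in the plane of the strained C1'–C6' triple bond at C1', and the C6' arylpotassium 18 should be captured by CO2 to give benzoate 19 before it finds a proton. The closest known reaction types are the fluoride-induced O-arylation of phenols with ortho-silylaryl triflates and the three-component coupling of arynes, amines and CO2 to anthranilic acids; the union of an aryloxide, an aryne and CO2 has no direct precedent. No ring is closed and no stereocenter is formed. The regioselectivity needed (oxygen on C1', charge on C6') should come from the 2-butyl-1,3-dioxolan-2-yl group on C5', which is bulky and inductively withdrawing and so sends the nucleophile to the remote aryne carbon, while the C3' methoxy group exerts only a weak bias. The chemoselectivity needed (carboxylation over protonation, O- over C-arylation) should come from the aprotic medium under excess CO2, from the substituted ortho and para positions of the aryloxide, and from masking the enolizable pentanoyl group as the dioxolane. The early transition state of aryne capture should tolerate the di-ortho-substituted aryloxide, and an excess of 16 with slow addition of 14 should limit O-arylation of 19 by the aryne.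

Step 9
Reactants: 20 2-[2,4-bis(methoxymethoxy)-6-pentylphenoxy]-6-(2-butyl-1,3-dioxolan-2-yl)-4-methoxybenzoic acid
Product: 21 2-(2,4-dihydroxy-6-pentylphenoxy)-4-methoxy-6-pentanoylbenzoic acid (CNP0189595.0)
Conditions: 3 M aq HCl, THF, 45 °C, dilute solution
Reagents that add atoms: water O
Why: Acid-catalysed acetal hydrolysis should remove the dioxolane and both methoxymethyl ethers in one operation, while the diaryl ether, the aryl methyl ether and the hindered carboxylic acid are stable.

**Compound list**

1 | olivetol (5-pentylbenzene-1,3-diol) | CCCCCc1cc(O)cc(O)c1 | starting material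
2 | 2,4-dihydroxy-6-pentylbenzaldehyde | CCCCCc1cc(O)cc(O)c1C=O | intermediate
3 | 2,4-bis(methoxymethoxy)-6-pentylbenzaldehyde | CCCCCc1cc(OCOC)cc(OCOC)c1C=O | intermediate
4 | 2,4-bis(methoxymethoxy)-6-pentylphenyl formate | CCCCCc1cc(OCOC)cc(OCOC)c1OC=O | intermediate
5 | 2,4-bis(methoxymethoxy)-6-pentylphenol | CCCCCc1cc(OCOC)cc(OCOC)c1O | intermediate
6 | 1,4-dimethoxybenzene | COc1ccc(OC)cc1 | starting material
7 | pentanoyl chloride | CCCCC(=O)Cl | starting material
8 | 1-(2,5-dimethoxyphenyl)pentan-1-one | CCCCC(=O)c1cc(OC)ccc1OC | intermediate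
9 | 1-(2-hydroxy-5-methoxyphenyl)pentan-1-one | CCCCC(=O)c1cc(OC)ccc1O | intermediate
10 | 1-(3-bromo-2-hydroxy-5-methoxyphenyl)pentan-1-one | CCCCC(=O)c1cc(OC)cc(Br)c1O | intermediate
11 | 2-bromo-6-(2-butyl-1,3-dioxolan-2-yl)-4-methoxyphenol | CCCCC1(OCCO1)c1cc(OC)cc(Br)c1O | intermediate
12 | [2-bromo-6-(2-butyl-1,3-dioxolan-2-yl)-4-methoxyphenoxy]trimethylsilane | CCCCC1(OCCO1)c1cc(OC)cc(Br)c1O[Si](C)(C)C | intermediate
13 | lithium 2-(2-butyl-1,3-dioxolan-2-yl)-4-methoxy-6-(trimethylsilyl)phenoxide | CCCCC1(OCCO1)c1cc(OC)cc([Si](C)(C)C)c1[O-].[Li+] | intermediate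
14 | 2-(2-butyl-1,3-dioxolan-2-yl)-4-methoxy-6-(trimethylsilyl)phenyl trifluoromethanesulfonate | CCCCC1(OCCO1)c1cc(OC)cc([Si](C)(C)C)c1OS(=O)(=O)C(F)(F)F | intermediate
15 | carbon dioxide | O=C=O | starting material
16 | potassium 2,4-bis(methoxymethoxy)-6-pentylphenoxide | CCCCCc1cc(OCOC)cc(OCOC)c1[O-].[K+] | intermediate
17 | 3-(2-butyl-1,3-dioxolan-2-yl)-5-methoxybenzyne (triple bond C1'–C6') | CCCCC1(OCCO1)C1=CC(OC)=CC#C1 | intermediate
18 | potassium 2-[2,4-bis(methoxymethoxy)-6-pentylphenoxy]-6-(2-butyl-1,3-dioxolan-2-yl)-4-methoxybenzen-1-ide (C6' arylpotassium) | CCCCCc1cc(OCOC)cc(OCOC)c1Oc1cc(OC)cc(C2(CCCC)OCCO2)[c-]1.[K+] | intermediate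
19 | potassium 2-[2,4-bis(methoxymethoxy)-6-pentylphenoxy]-6-(2-butyl-1,3-dioxolan-2-yl)-4-methoxybenzoate | CCCCCc1cc(OCOC)cc(OCOC)c1Oc1cc(OC)cc(C2(CCCC)OCCO2)c1C(=O)[O-].[K+] | intermediate
20 | 2-[2,4-bis(methoxymethoxy)-6-pentylphenoxy]-6-(2-butyl-1,3-dioxolan-2-yl)-4-methoxybenzoic acid | CCCCCc1cc(OCOC)cc(OCOC)c1Oc1cc(OC)cc(C2(CCCC)OCCO2)c1C(=O)O | intermediate
21 | 2-(2,4-dihydroxy-6-pentylphenoxy)-4-methoxy-6-pentanoylbenzoic acid | CCCCCc1cc(O)cc(O)c1Oc1cc(OC)cc(C(=O)CCCC)c1C(=O)O | target

**Step count and risks**

Total step count: 9 (steps 1–3 for ring A, steps 4–7 for ring B, steps 8 and 9 after the union). Longest linear sequence: 6 steps (steps 4 to 9, from 1,4-dimethoxybenzene).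

Steps most likely to fail:

1. Step 8 (proposed new method). The C6' aryl anion may be protonated before it is carboxylated, which would give plain O-arylation. The aryloxide may add through the oxygen of its CO2 adduct, leading to an ester instead of the ether. Attack may go partly to C6' instead of C1'. The product carboxylate may be arylated by further aryne. Fallback by known chemistry, setting out from 11 and 5 and returning at 20: the C6' hydroxyl of 11 is benzylated (BnBr, K2CO3, DMF) to 2-[2-(benzyloxy)-3-bromo-5-methoxyphenyl]-2-butyl-1,3-dioxolane F1. Palladium-catalysed C–O coupling of F1 with 5 (Pd(OAc)2, 2-(di-tert-butylphosphino)-2',4',6'-triisopropylbiphenyl, K3PO4, toluene, 100 °C) should give 2-{2-(benzyloxy)-3-[2,4-bis(methoxymethoxy)-6-pentylphenoxy]-5-methoxyphenyl}-2-butyl-1,3-dioxolane F2. Hydrogenolysis (H2, Pd/C, EtOAc) should free 2-[2,4-bis(methoxymethoxy)-6-pentylphenoxy]-6-(2-butyl-1,3-dioxolan-2-yl)-4-methoxyphenol F3. Triflation (Tf2O, pyridine, CH2Cl2, 0 °C) should give 2-[2,4-bis(methoxymethoxy)-6-pentylphenoxy]-6-(2-butyl-1,3-dioxolan-2-yl)-4-methoxyphenyl trifluoromethanesulfonate F4. Palladium-catalysed hydroxycarbonylation of F4 (Pd(OAc)2, 1,1'-bis(diphenylphosphino)ferrocene, KOAc, CO 1 atm, DMSO, 70 °C) should then give 20. Here the ether bond is made by cross-coupling at the bromine-bearing C1' and the carboxyl is introduced afterwards at C6'.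

2. Step 6. The ketalization may stall, because the ketone is hydrogen-bonded to the ortho hydroxyl and conjugated with it, so the equilibrium and rate are unfavourable. Fallback, setting out from 9 and returning at 11: the phenol is first benzylated (BnBr, K2CO3, acetone, reflux) to 1-[2-(benzyloxy)-5-methoxyphenyl]pentan-1-one F5. The no longer hydrogen-bonded ketone is ketalized (ethylene glycol, p-TsOH·H2O cat., toluene, Dean–Stark) to 2-[2-(benzyloxy)-5-methoxyphenyl]-2-butyl-1,3-dioxolane F6. Hydrogenolysis (H2, Pd/C, EtOAc) should give 2-(2-butyl-1,3-dioxolan-2-yl)-4-methoxyphenol F7. Bromination of F7 ortho to the hydroxyl (NBS, MeCN, 0 °C) should give 11. The bromine is thus introduced only after the benzyl group has been removed, so hydrogenolysis cannot debrominate.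

3. Step 9. Formaldehyde released from the methoxymethyl ethers may be captured under acid by the very electron-rich ring A resorcinol (hydroxymethylation or methylene bridging), or the cleavage may stop short. Fallback, setting out from 2 and returning at 21, with benzyl ethers in place of the methoxymethyl ethers: benzylation (BnBr, K2CO3, DMF, 60 °C) should give 2,4-bis(benzyloxy)-6-pentylbenzaldehyde F8. Oxidation with mCPBA in CH2Cl2 should give 2,4-bis(benzyloxy)-6-pentylphenyl formate F9, which is methanolysed (K2CO3 cat., MeOH) to 2,4-bis(benzyloxy)-6-pentylphenol F10. Union of F10 with 14 and 15 under the conditions of step 8 (through aryne 17) should give 2-[2,4-bis(benzyloxy)-6-pentylphenoxy]-6-(2-butyl-1,3-dioxolan-2-yl)-4-methoxybenzoic acid F11. Hydrogenolysis (H2, Pd/C, EtOAc), with the ketone still masked so that it is not reduced, should give 2-(2-butyl-1,3-dioxolan-2-yl)-6-(2,4-dihydroxy-6-pentylphenoxy)-4-methoxybenzoic acid F12. Brief treatment of F12 with 1 M aq HCl in THF at rt should give 21 without any formaldehyde being formed.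

**Further compounds**

F1 | step 8 | 2-[2-(benzyloxy)-3-bromo-5-methoxyphenyl]-2-butyl-1,3-dioxolane | CCCCC1(OCCO1)c1cc(OC)cc(Br)c1OCc1ccccc1
F2 | step 8 | 2-{2-(benzyloxy)-3-[2,4-bis(methoxymethoxy)-6-pentylphenoxy]-5-methoxyphenyl}-2-butyl-1,3-dioxolane | CCCCCc1cc(OCOC)cc(OCOC)c1Oc1cc(OC)cc(C2(CCCC)OCCO2)c1OCc1ccccc1
F3 | step 8 | 2-[2,4-bis(methoxymethoxy)-6-pentylphenoxy]-6-(2-butyl-1,3-dioxolan-2-yl)-4-methoxyphenol | CCCCCc1cc(OCOC)cc(OCOC)c1Oc1cc(OC)cc(C2(CCCC)OCCO2)c1O
F4 | step 8 | 2-[2,4-bis(methoxymethoxy)-6-pentylphenoxy]-6-(2-butyl-1,3-dioxolan-2-yl)-4-methoxyphenyl trifluoromethanesulfonate | CCCCCc1cc(OCOC)cc(OCOC)c1Oc1cc(OC)cc(C2(CCCC)OCCO2)c1OS(=O)(=O)C(F)(F)F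
F5 | step 6 | 1-[2-(benzyloxy)-5-methoxyphenyl]pentan-1-one | CCCCC(=O)c1cc(OC)ccc1OCc1ccccc1
F6 | step 6 | 2-[2-(benzyloxy)-5-methoxyphenyl]-2-butyl-1,3-dioxolane | CCCCC1(OCCO1)c1cc(OC)ccc1OCc1ccccc1
F7 | step 6 | 2-(2-butyl-1,3-dioxolan-2-yl)-4-methoxyphenol | CCCCC1(OCCO1)c1cc(OC)ccc1O
F8 | step 9 | 2,4-bis(benzyloxy)-6-pentylbenzaldehyde | CCCCCc1cc(OCc2ccccc2)cc(OCc2ccccc2)c1C=O
F9 | step 9 | 2,4-bis(benzyloxy)-6-pentylphenyl formate | CCCCCc1cc(OCc2ccccc2)cc(OCc2ccccc2)c1OC=O
F10 | step 9 | 2,4-bis(benzyloxy)-6-pentylphenol | CCCCCc1cc(OCc2ccccc2)cc(OCc2ccccc2)c1O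
F11 | step 9 | 2-[2,4-bis(benzyloxy)-6-pentylphenoxy]-6-(2-butyl-1,3-dioxolan-2-yl)-4-methoxybenzoic acid | CCCCCc1cc(OCc2ccccc2)cc(OCc2ccccc2)c1Oc1cc(OC)cc(C2(CCCC)OCCO2)c1C(=O)O
F12 | step 9 | 2-(2-butyl-1,3-dioxolan-2-yl)-6-(2,4-dihydroxy-6-pentylphenoxy)-4-methoxybenzoic acid | CCCCCc1cc(O)cc(O)c1Oc1cc(OC)cc(C2(CCCC)OCCO2)c1C(=O)O
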